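**Retrosynthetic overview**
- Target ⇒ late acyl/protecting-group adjustments ⇒ C8–C9 union by chelation-controlled Hosomi–Sakurai addition of a spiroketal allylsilane to a C1–C8 aldehyde; C10 is set afterwards by OH-directed hydrogenation.
- Spiroketal allylsilane ⇒ C2-symmetric spiroketal dialdehyde, whose symmetry is broken by one chelation-controlled vinyl-Grignard addition (C11); the other CHO becomes the C21/C22 ketol.
- C2-symmetric spiroketal ⇒ Claisen self-condensation and decarboxylation of two molecules of one cis-4,6-disubstituted δ-lactone; rings A and B close together in one thermodynamic spiroketalisation.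
- δ-Lactone ⇒ enantioselective dearomatising hydrogenation of 6-(benzyloxymethyl)-4-methyl-2-pyrone, made from 4,6-dimethyl-2-pyrone (sets C12/C14 and, after dimerisation, C18/C20).
- C1–C8 aldehyde ⇒ Brown anti-crotylation of dimethoxyacetaldehyde, then a Felkin/1,3-anti vinylogous Mukaiyama aldol with the tiglate dienolate.

Assumption: locants C1–C23 follow the target chain from the ester carbon (C1) through the spiro carbon (C16) to the ketone methyl (C23); ring A = O/C12–C16, ring B = O/C16–C20.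
Assumption: (S)-MeO-BIPHEP is taken as the ligand antipode that gives the 6S lactone in step 3; if the sense is opposite, its mirror image is used.

**Route**

Step 1
Reactants: 1 4,6-dimethyl-2H-pyran-2-one
Product: 2 4-methyl-2-oxo-2H-pyran-6-carbaldehyde
Conditions: SeO2 (1.5 equiv), 1,4-dioxane, 160 °C, sealed tube
Reagents that add atoms: selenium dioxide, O=[Se]=O
Why: Riley allylic oxidation, whose ene step needs the electron-rich enol-ether-type C5=C6 bond, so the 6-methyl rather than the 4-methyl on the electron-poor enoate carbon is oxidised to the aldehyde.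

Step 2
Reactants: 2 4-methyl-2-oxo-2H-pyran-6-carbaldehyde
Product: 3 6-[(benzyloxy)methyl]-4-methyl-2H-pyran-2-one
Conditions: BnOSiMe3, Et3SiH, Me3SiOTf (10 mol%), CH2Cl2, −78 → 0 °C
Reagents that add atoms: benzyloxytrimethylsilane, C[Si](C)(C)OCc1ccccc1
Why: Lewis-acid-catalysed reductive etherification (the silyl ether adds to the aldehyde and Et3SiH reduces the oxocarbenium ion) installs in one operation a benzyl ether that survives homogeneous hydrogenation, NaH and aqueous acid.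

Step 3
Reactants: 3 6-[(benzyloxy)methyl]-4-methyl-2H-pyran-2-one
Product: 5 (4S,6S)-6-[(benzyloxy)methyl]-4-methyltetrahydro-2H-pyran-2-one, via dihydropyranone 4 (not isolated)
Conditions: H2 (60 bar), Ru(OAc)2[(S)-MeO-BIPHEP] (1 mol%), HBF4·OEt2 (2 mol%), i-PrOH/CH2Cl2, 60 °C; then 100 bar, 80 °C
Reagents that add atoms: none
Why: Enantioselective dearomatising hydrogenation of a 2-pyrone with a cationic Ru–atropisomeric diphosphine catalyst, in which the first H2 adds to the C5=C6 enol-ester bond and sets C6 (future C12 and C20) under catalyst control and the second adds to C3=C4 anti to the C6 substituent to give the cis lactone (future C14 and C18).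

Step 4
Reactants: 5 (4S,6S)-6-[(benzyloxy)methyl]-4-methyltetrahydro-2H-pyran-2-one (two molecules)
Product: 8 (2S,4S,6S,8S,10S)-2,8-bis[(benzyloxy)methyl]-4,10-dimethyl-1,7-dioxaspiro[5.5]undecane, via acyl-lactone 6 (not isolated), via keto-diol 7 (not isolated)
Conditions: NaH (0.55 equiv), THF, 0 → 60 °C; then 2 M aq HCl, AcOH, 70 °C
Reagents that add atoms: none
Why: Claisen self-condensation of the lactone enolate on a second lactone, then acid hydrolysis, decarboxylation of the β-keto acid and thermodynamic spiroketalisation of the C2-symmetric keto-diol, which closes rings A and B at once to the doubly anomeric all-equatorial spiroketal (C16 = S) and raises the ee because the heterochiral dimer is a separable diastereomer.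

Step 5
Reactants: 8 (2S,4S,6S,8S,10S)-2,8-bis[(benzyloxy)methyl]-4,10-dimethyl-1,7-dioxaspiro[5.5]undecane
Product: 9 [(2S,4S,6S,8S,10S)-4,10-dimethyl-1,7-dioxaspiro[5.5]undecane-2,8-diyl]dimethanol
Conditions: H2 (1 atm), Pd(OH)2/C, EtOAc/MeOH, rt
Reagents that add atoms: none
Why: Hydrogenolysis of the two benzyl ethers in a substrate with no other reducible group.

Step 6
Reactants: 9 [(2S,4S,6S,8S,10S)-4,10-dimethyl-1,7-dioxaspiro[5.5]undecane-2,8-diyl]dimethanol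
Product: 10 (2S,4S,6S,8S,10S)-4,10-dimethyl-1,7-dioxaspiro[5.5]undecane-2,8-dicarbaldehyde
Conditions: Dess–Martin periodinane (2.5 equiv), NaHCO3, CH2Cl2, 0 °C → rt
Reagents that add atoms: none
Why: Buffered Dess–Martin oxidation of both primary alcohols gives the C2-symmetric α-alkoxy dialdehyde without epimerisation, and any epimerisation would in any case return to the equatorial isomer.

Step 7
Reactants: 10 (2S,4S,6S,8S,10S)-4,10-dimethyl-1,7-dioxaspiro[5.5]undecane-2,8-dicarbaldehyde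
Product: 12 (2S,4S,6S,8S,10S)-4,10-dimethyl-8-{(1S)-1-[(triethylsilyl)oxy]-2-[(trimethylsilyl)methyl]prop-2-en-1-yl}-1,7-dioxaspiro[5.5]undecane-2-carbaldehyde, via hydroxy-aldehyde 11 (not isolated)
Conditions: MgBr2·OEt2 (2 equiv), CH2Cl2, −78 °C; CH2=C(MgBr)CH2SiMe3 (0.6 equiv, Et2O); then Et3SiOTf, 2,6-lutidine, −78 → −40 °C; unreacted 10 recovered and recycled
Reagents that add atoms: [1-(trimethylsilylmethyl)vinyl]magnesium bromide, C=C([Mg]Br)C[Si](C)(C)C; triethylsilyl triflate, CC[Si](CC)(CC)OS(=O)(=O)C(F)(F)F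
Why: Symmetry-breaking mono-addition of a vinyl Grignard reagent to the two homotopic formyl groups, so that one mono-adduct forms and Cram-chelate control (Mg bridging C=O and the ring oxygen) gives the 11,12-syn (11S) carbinol, trapped in the flask as its TES ether.

Step 8
Reactants: 12 (2S,4S,6S,8S,10S)-4,10-dimethyl-8-{(1S)-1-[(triethylsilyl)oxy]-2-[(trimethylsilyl)methyl]prop-2-en-1-yl}-1,7-dioxaspiro[5.5]undecane-2-carbaldehyde
Product: 15 (1R)-1-[(tert-butyldimethylsilyl)oxy]-1-[(2S,4S,6S,8S,10S)-4,10-dimethyl-8-{(1S)-1-[(triethylsilyl)oxy]-2-[(trimethylsilyl)methyl]prop-2-en-1-yl}-1,7-dioxaspiro[5.5]undecan-2-yl]propan-2-one, via alkoxide adduct 13 (not isolated), via silyl enol-ether 14 (not isolated)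
Conditions: CH2=C(OEt)Li (from ethyl vinyl ether, t-BuLi, THF), MgBr2·OEt2, CH2Cl2/Et2O, −78 °C; then t-BuMe2SiOTf, 2,6-lutidine, −78 → 0 °C; then 5% aq oxalic acid, THF, 0 °C
Reagents that add atoms: (1-ethoxyvinyl)lithium, [Li]C(=C)OCC; tert-butyldimethylsilyl triflate, CC(C)(C)[Si](C)(C)OS(=O)(=O)C(F)(F)F; water, O
Why: Chelation-controlled addition of an acetyl-anion equivalent to the remaining α-alkoxy aldehyde sets C21 (20,21-syn, 21R) by the same Cram-chelate model, the alkoxide is silylated in the flask, and mild acid hydrolysis of the enol ether unveils the methyl ketone.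

Step 9
Reactants: 16 2,2-dimethoxyacetaldehyde
Product: 17 (2S,3S)-1,1-dimethoxy-3-methylpent-4-en-2-ol
Conditions: trans-2-butene, n-BuLi, KOt-Bu, THF, −78 → −45 °C; (−)-Ipc2BOMe; BF3·OEt2; then 16, −78 °C; NaOH, H2O2
Reagents that add atoms: (E)-crotyldiisopinocampheylborane (crotyl group from trans-2-butene), C/C=C/CB([C@@H]1C[C@@H]2C[C@H]([C@H]1C)C2(C)C)[C@@H]3C[C@@H]4C[C@H]([C@H]3C)C4(C)C
Why: Brown (E)-crotylboration through a closed chair transition state gives the anti adduct, and the isopinocampheyl groups of the (+)-α-pinene series direct Si-face attack to set C7 and C6 as (S,S).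

Step 10
Reactants: 17 (2S,3S)-1,1-dimethoxy-3-methylpent-4-en-2-ol
Product: 18 1-({[(2S,3S)-1,1-dimethoxy-3-methylpent-4-en-2-yl]oxy}methyl)-4-methoxybenzene
Conditions: NaH, 4-MeOC6H4CH2Cl, Bu4NI (cat.), DMF, 0 °C → rt
Reagents that add atoms: 4-methoxybenzyl chloride, COc1ccc(CCl)cc1
Why: Williamson etherification installs the PMB ether that will later act as the chelating group at C7.

Step 11
Reactants: 18 1-({[(2S,3S)-1,1-dimethoxy-3-methylpent-4-en-2-yl]oxy}methyl)-4-methoxybenzene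
Product: 19 (2R,3S)-4,4-dimethoxy-3-[(4-methoxybenzyl)oxy]-2-methylbutanal
Conditions: O3, CH2Cl2, −78 °C (stopped at first excess); PPh3; used crude
Reagents that add atoms: ozone, [O-][O+]=O
Why: Ozonolysis with reductive work-up cleaves the only alkene to the anti-α-methyl-β-alkoxy aldehyde, which is used at once to avoid α-epimerisation (2R here only through a CIP priority change).

Step 12
Reactants: 20 methyl (2E)-2-methylbut-2-enoate (methyl tiglate)
Product: 21 [(1-methoxy-2-methylbuta-1,3-dien-1-yl)oxy]trimethylsilane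
Conditions: LiN(i-Pr)2, THF/DMPU, −78 °C; Me3SiCl
Reagents that add atoms: chlorotrimethylsilane, C[Si](C)(C)Cl
Why: γ-Deprotonation of the enoate and O-silylation of the dienolate give the silyl dienol ether needed for the vinylogous aldol.

Step 13
Reactants: 19 (2R,3S)-4,4-dimethoxy-3-[(4-methoxybenzyl)oxy]-2-methylbutanal; 21 [(1-methoxy-2-methylbuta-1,3-dien-1-yl)oxy]trimethylsilane
Product: 22 methyl (2E,5R,6S,7S)-5-hydroxy-8,8-dimethoxy-7-[(4-methoxybenzyl)oxy]-2,6-dimethyloct-2-enoate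
Conditions: BF3·OEt2 (1.1 equiv), CH2Cl2, −78 °C
Reagents that add atoms: none
Why: Vinylogous Mukaiyama aldol through an open transition state, in which Felkin–Anh control by the α-methyl group and 1,3-anti induction by the β-OPMB group reinforce each other for this anti aldehyde to give 5,6-syn-5,7-anti (5R), with γ-attack giving the (E)-enoate.

Step 14
Reactants: 22 methyl (2E,5R,6S,7S)-5-hydroxy-8,8-dimethoxy-7-[(4-methoxybenzyl)oxy]-2,6-dimethyloct-2-enoate
Product: 23 methyl (2E,5R,6S,7S)-8,8-dimethoxy-7-[(4-methoxybenzyl)oxy]-2,6-dimethyl-5-(propanoyloxy)oct-2-enoate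
Conditions: (EtCO)2O, Et3N, 4-(dimethylamino)pyridine (cat.), CH2Cl2, 0 °C → rt
Reagents that add atoms: propanoic anhydride, CCC(=O)OC(=O)CC
Why: DMAP-catalysed acylation puts the C5 propanoate in place early, when C5 carries the only free hydroxyl.

Step 15
Reactants: 23 methyl (2E,5R,6S,7S)-8,8-dimethoxy-7-[(4-methoxybenzyl)oxy]-2,6-dimethyl-5-(propanoyloxy)oct-2-enoate
Product: 24 methyl (2E,5R,6S,7S)-7-[(4-methoxybenzyl)oxy]-2,6-dimethyl-8-oxo-5-(propanoyloxy)oct-2-enoate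
Conditions: 1 M aq HCl/THF (1:3), 40 °C
Reagents that add atoms: water, O
Why: Dilute-acid hydrolysis of the dimethyl acetal frees the C8 aldehyde under conditions that leave the PMB ether and the esters intact.

Step 16
Reactants: 15 (1R)-1-[(tert-butyldimethylsilyl)oxy]-1-[(2S,4S,6S,8S,10S)-4,10-dimethyl-8-{(1S)-1-[(triethylsilyl)oxy]-2-[(trimethylsilyl)methyl]prop-2-en-1-yl}-1,7-dioxaspiro[5.5]undecan-2-yl]propan-2-one; 24 methyl (2E,5R,6S,7S)-7-[(4-methoxybenzyl)oxy]-2,6-dimethyl-8-oxo-5-(propanoyloxy)oct-2-enoate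
Product: 25 coupled C1–C23 homoallylic alcohol (C5 O-propanoyl; C7 O-PMB; C8 OH; C10=CH2; C11 O-SiEt3; C21 O-SiMe2t-Bu; 2E,5R,6S,7S,8S,11S,12S,14S,16S,18S,20S,21R)
Conditions: SnCl4 (1.05 equiv) precomplexed with 24, CH2Cl2, −78 °C; then 15 (1.2 equiv); aq NaHCO3
Reagents that add atoms: none
Why: Hosomi–Sakurai allylation in which SnCl4 chelates the C8 carbonyl and the C7 PMB ether, so the 2-substituted allylsilane attacks the open face of the Cram chelate to give the 7,8-syn (8S) alcohol and loss of silicon leaves the C10 exocyclic methylene.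

Step 17
Reactants: 25 coupled C1–C23 homoallylic alcohol
Product: 26 C8 3-methylbutanoate of 25 (C5 O-propanoyl; C7 O-PMB; C8 O-isovaleryl; C10=CH2; C11 O-SiEt3; C21 O-SiMe2t-Bu; 2E,5R,6S,7S,8S,11S,12S,14S,16S,18S,20S,21R)
Conditions: (i-BuCO)2O, Et3N, 4-(dimethylamino)pyridine, CH2Cl2, rt
Reagents that add atoms: 3-methylbutanoic anhydride, CC(C)CC(=O)OC(=O)CC(C)C
Why: DMAP-catalysed acylation of the only free hydroxyl installs the C8 ester and removes C8–OH as a competing directing group for the later hydrogenation.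

Step 18
Reactants: 26 C8 3-methylbutanoate of 25
Product: 27 C11 alcohol (C5 O-propanoyl; C7 O-PMB; C8 O-isovaleryl; C10=CH2; C11 OH; C21 O-SiMe2t-Bu; 2E,5R,6S,7S,8S,11S,12S,14S,16S,18S,20S,21R)
Conditions: pyridinium p-toluenesulfonate, MeOH/CH2Cl2, 0 °C
Reagents that add atoms: none
Why: Mild acid methanolysis cleaves the triethylsilyl ether selectively while the bulkier tert-butyldimethylsilyl ether, the PMB ether and the thermodynamic spiroketal stay intact.

Step 19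
Reactants: 27 C11 alcohol
Product: 28 C10-methyl alcohol (C5 O-propanoyl; C7 O-PMB; C8 O-isovaleryl; C11 OH; C21 O-SiMe2t-Bu; 2E,5R,6S,7S,8S,10S,11S,12S,14S,16S,18S,20S,21R)
Conditions: H2 (55 bar), [Rh(nbd)(dppb)]BF4 (15 mol%), CH2Cl2, rt
Reagents that add atoms: none
Why: Hydroxyl-directed hydrogenation in which the cationic Rh binds the allylic C11–OH and the 1,1-disubstituted alkene and delivers H2 in the conformer of least A(1,2) strain to give the 10,11-anti (10S) methyl centre, leaving the unactivated trisubstituted enoate untouched.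

Step 20
Reactants: 28 C10-methyl alcohol
Product: 29 C8/C11 bis(3-methylbutanoate) (C5 O-propanoyl; C7 O-PMB; C21 O-SiMe2t-Bu; 2E,5R,6S,7S,8S,10S,11S,12S,14S,16S,18S,20S,21R)
Conditions: (i-BuCO)2O, 4-(dimethylamino)pyridine (1.5 equiv), pyridine, CH2Cl2, 35 °C
Reagents that add atoms: 3-methylbutanoic anhydride, CC(C)CC(=O)OC(=O)CC(C)C
Why: Forcing DMAP-mediated acylation of the hindered C11 hydroxyl, the only free OH, completes the second isovalerate.

Step 21
Reactants: 29 C8/C11 bis(3-methylbutanoate)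
Product: 30 C7 alcohol (C5 O-propanoyl; C7 OH; C8 and C11 O-isovaleryl; C21 O-SiMe2t-Bu; 2E,5R,6R,7S,8S,10S,11S,12S,14S,16S,18S,20S,21R where 6R reflects only a CIP priority change)
Conditions: DDQ, CH2Cl2/pH 7 buffer, 0 °C
Reagents that add atoms: none
Why: Oxidative cleavage of the PMB ether by DDQ under buffered neutral conditions frees C7–OH without touching esters, silyl ether or spiroketal and with minimal acyl migration.

Step 22
Reactants: 30 C7 alcohol
Product: 31 C21 O-tert-butyldimethylsilyl ether of the target (2E,5R,6S,7S,8S,10S,11S,12S,14S,16S,18S,20S,21R)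
Conditions: Ac2O, pyridine, 4-(dimethylamino)pyridine (cat.), CH2Cl2, 0 °C
Reagents that add atoms: acetic anhydride, CC(=O)OC(C)=O
Why: Fast DMAP-catalysed acetylation of the freshly freed C7–OH completes the acyl pattern before any 1,2-acyl migration.

Step 23
Reactants: 31 C21 O-tert-butyldimethylsilyl ether of the target
Product: 32 target CNP0165569.4 (2E,5R,6S,7S,8S,10S,11S,12S,14S,16S,18S,20S,21R)
Conditions: HF·pyridine, pyridine, THF, 0 °C → rt
Reagents that add atoms: none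
Why: Buffered fluoride desilylation under non-basic conditions liberates the C21 hydroxyl without epimerising the α-ketol or disturbing the five esters and the spiroketal.

**Compound list**

1 | 4,6-dimethyl-2H-pyran-2-one | CC1=CC(=O)OC(C)=C1 | starting material
2 | 4-methyl-2-oxo-2H-pyran-6-carbaldehyde | CC1=CC(=O)OC(C=O)=C1 | intermediate
3 | 6-[(benzyloxy)methyl]-4-methyl-2H-pyran-2-one | CC1=CC(=O)OC(COCc2ccccc2)=C1 | intermediate
4 | (6S)-6-[(benzyloxy)methyl]-4-methyl-5,6-dihydro-2H-pyran-2-one | C(OCc1ccccc1)[C@@H]2CC(C)=CC(=O)O2 | intermediate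
5 | (4S,6S)-6-[(benzyloxy)methyl]-4-methyltetrahydro-2H-pyran-2-one | C(OCc1ccccc1)[C@@H]2C[C@H](C)CC(=O)O2 | intermediate
6 | (4S,6S)-6-[(benzyloxy)methyl]-3-[(3S,5S)-6-(benzyloxy)-5-hydroxy-3-methylhexanoyl]-4-methyltetrahydro-2H-pyran-2-one (C3 epimers, present as sodium enolate) | C(OCc1ccccc1)[C@@H]2C[C@H](C)C(C(=O)C[C@@H](C)C[C@H](O)COCc3ccccc3)C(=O)O2 | intermediate
7 | (2S,4S,8S,10S)-1,11-bis(benzyloxy)-2,10-dihydroxy-4,8-dimethylundecan-6-one | C(OCc1ccccc1)[C@@H](O)C[C@H](C)CC(=O)C[C@@H](C)C[C@H](O)COCc2ccccc2 | intermediate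
8 | (2S,4S,6S,8S,10S)-2,8-bis[(benzyloxy)methyl]-4,10-dimethyl-1,7-dioxaspiro[5.5]undecane | C(OCc1ccccc1)[C@@H]2C[C@H](C)C[C@]3(C[C@@H](C)C[C@@H](COCc4ccccc4)O3)O2 | intermediate
9 | [(2S,4S,6S,8S,10S)-4,10-dimethyl-1,7-dioxaspiro[5.5]undecane-2,8-diyl]dimethanol | OC[C@@H]1C[C@H](C)C[C@]2(C[C@@H](C)C[C@@H](CO)O2)O1 | intermediate
10 | (2S,4S,6S,8S,10S)-4,10-dimethyl-1,7-dioxaspiro[5.5]undecane-2,8-dicarbaldehyde | O=C[C@@H]1C[C@H](C)C[C@]2(C[C@@H](C)C[C@@H](C=O)O2)O1 | intermediate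
11 | (2S,4S,6S,8S,10S)-8-{(1S)-1-hydroxy-2-[(trimethylsilyl)methyl]prop-2-en-1-yl}-4,10-dimethyl-1,7-dioxaspiro[5.5]undecane-2-carbaldehyde (formed as its magnesium alkoxide) | C=C(C[Si](C)(C)C)[C@H](O)[C@@H]1C[C@H](C)C[C@]2(C[C@@H](C)C[C@@H](C=O)O2)O1 | intermediate
12 | (2S,4S,6S,8S,10S)-4,10-dimethyl-8-{(1S)-1-[(triethylsilyl)oxy]-2-[(trimethylsilyl)methyl]prop-2-en-1-yl}-1,7-dioxaspiro[5.5]undecane-2-carbaldehyde | C=C(C[Si](C)(C)C)[C@H](O[Si](CC)(CC)CC)[C@@H]1C[C@H](C)C[C@]2(C[C@@H](C)C[C@@H](C=O)O2)O1 | intermediate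
13 | (1R)-1-[(2S,4S,6S,8S,10S)-4,10-dimethyl-8-{(1S)-1-[(triethylsilyl)oxy]-2-[(trimethylsilyl)methyl]prop-2-en-1-yl}-1,7-dioxaspiro[5.5]undecan-2-yl]-2-ethoxyprop-2-en-1-ol (formed as its magnesium alkoxide) | C=C(C[Si](C)(C)C)[C@H](O[Si](CC)(CC)CC)[C@@H]1C[C@H](C)C[C@]2(C[C@@H](C)C[C@@H]([C@@H](O)C(=C)OCC)O2)O1 | intermediate
14 | O-tert-butyldimethylsilyl ether of 13 (1R) | C=C(C[Si](C)(C)C)[C@H](O[Si](CC)(CC)CC)[C@@H]1C[C@H](C)C[C@]2(C[C@@H](C)C[C@@H]([C@@H](O[Si](C)(C)C(C)(C)C)C(=C)OCC)O2)O1 | intermediate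
15 | (1R)-1-[(tert-butyldimethylsilyl)oxy]-1-[(2S,4S,6S,8S,10S)-4,10-dimethyl-8-{(1S)-1-[(triethylsilyl)oxy]-2-[(trimethylsilyl)methyl]prop-2-en-1-yl}-1,7-dioxaspiro[5.5]undecan-2-yl]propan-2-one | C=C(C[Si](C)(C)C)[C@H](O[Si](CC)(CC)CC)[C@@H]1C[C@H](C)C[C@]2(C[C@@H](C)C[C@@H]([C@@H](O[Si](C)(C)C(C)(C)C)C(C)=O)O2)O1 | intermediate
16 | 2,2-dimethoxyacetaldehyde | COC(OC)C=O | starting material
17 | (2S,3S)-1,1-dimethoxy-3-methylpent-4-en-2-ol | C=C[C@H](C)[C@H](O)C(OC)OC | intermediate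
18 | 1-({[(2S,3S)-1,1-dimethoxy-3-methylpent-4-en-2-yl]oxy}methyl)-4-methoxybenzene | C=C[C@H](C)[C@H](OCc1ccc(OC)cc1)C(OC)OC | intermediate
19 | (2R,3S)-4,4-dimethoxy-3-[(4-methoxybenzyl)oxy]-2-methylbutanal | O=C[C@H](C)[C@H](OCc1ccc(OC)cc1)C(OC)OC | intermediate
20 | methyl (2E)-2-methylbut-2-enoate | C/C=C(\C)C(=O)OC | starting material
21 | [(1-methoxy-2-methylbuta-1,3-dien-1-yl)oxy]trimethylsilane (ketene-acetal geometry not defined) | C=CC(C)=C(OC)O[Si](C)(C)C | intermediate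
22 | methyl (2E,5R,6S,7S)-5-hydroxy-8,8-dimethoxy-7-[(4-methoxybenzyl)oxy]-2,6-dimethyloct-2-enoate | O[C@H](C/C=C(\C)C(=O)OC)[C@H](C)[C@H](OCc1ccc(OC)cc1)C(OC)OC | intermediate
23 | methyl (2E,5R,6S,7S)-8,8-dimethoxy-7-[(4-methoxybenzyl)oxy]-2,6-dimethyl-5-(propanoyloxy)oct-2-enoate | CCC(=O)O[C@H](C/C=C(\C)C(=O)OC)[C@H](C)[C@H](OCc1ccc(OC)cc1)C(OC)OC | intermediate
24 | methyl (2E,5R,6S,7S)-7-[(4-methoxybenzyl)oxy]-2,6-dimethyl-8-oxo-5-(propanoyloxy)oct-2-enoate | CCC(=O)O[C@H](C/C=C(\C)C(=O)OC)[C@H](C)[C@H](OCc1ccc(OC)cc1)C=O | intermediate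
25 | coupled C1–C23 homoallylic alcohol: C5 O-propanoyl, C7 O-PMB, C8 OH, C10=CH2, C11 O-SiEt3, C21 O-SiMe2t-Bu; (2E,5R,6S,7S,8S,11S,12S,14S,16S,18S,20S,21R) | CCC(=O)O[C@H](C/C=C(\C)C(=O)OC)[C@H](C)[C@H](OCc1ccc(OC)cc1)[C@H](CC(=C)[C@H](O[Si](CC)(CC)CC)[C@@H]2C[C@H](C)C[C@]3(C[C@@H](C)C[C@@H]([C@@H](O[Si](C)(C)C(C)(C)C)C(C)=O)O3)O2)O | intermediate
26 | C8 3-methylbutanoate of 25; (2E,5R,6S,7S,8S,11S,12S,14S,16S,18S,20S,21R) | CCC(=O)O[C@H](C/C=C(\C)C(=O)OC)[C@H](C)[C@H](OCc1ccc(OC)cc1)[C@H](CC(=C)[C@H](O[Si](CC)(CC)CC)[C@@H]2C[C@H](C)C[C@]3(C[C@@H](C)C[C@@H]([C@@H](O[Si](C)(C)C(C)(C)C)C(C)=O)O3)O2)OC(=O)CC(C)C | intermediate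
27 | C11 alcohol: as 26 with C11 OH; (2E,5R,6S,7S,8S,11S,12S,14S,16S,18S,20S,21R) | CCC(=O)O[C@H](C/C=C(\C)C(=O)OC)[C@H](C)[C@H](OCc1ccc(OC)cc1)[C@H](CC(=C)[C@H](O)[C@@H]2C[C@H](C)C[C@]3(C[C@@H](C)C[C@@H]([C@@H](O[Si](C)(C)C(C)(C)C)C(C)=O)O3)O2)OC(=O)CC(C)C | intermediate
28 | C10-methyl alcohol: as 27 with C10 H/CH3; (2E,5R,6S,7S,8S,10S,11S,12S,14S,16S,18S,20S,21R) | CCC(=O)O[C@H](C/C=C(\C)C(=O)OC)[C@H](C)[C@H](OCc1ccc(OC)cc1)[C@H](C[C@H](C)[C@H](O)[C@@H]2C[C@H](C)C[C@]3(C[C@@H](C)C[C@@H]([C@@H](O[Si](C)(C)C(C)(C)C)C(C)=O)O3)O2)OC(=O)CC(C)C | intermediate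
29 | C8/C11 bis(3-methylbutanoate): C7 O-PMB, C21 O-SiMe2t-Bu; (2E,5R,6S,7S,8S,10S,11S,12S,14S,16S,18S,20S,21R) | CCC(=O)O[C@H](C/C=C(\C)C(=O)OC)[C@H](C)[C@H](OCc1ccc(OC)cc1)[C@H](C[C@H](C)[C@H](OC(=O)CC(C)C)[C@@H]2C[C@H](C)C[C@]3(C[C@@H](C)C[C@@H]([C@@H](O[Si](C)(C)C(C)(C)C)C(C)=O)O3)O2)OC(=O)CC(C)C | intermediate
30 | C7 alcohol: as 29 with C7 OH; (2E,5R,6R,7S,8S,10S,11S,12S,14S,16S,18S,20S,21R) | CCC(=O)O[C@H](C/C=C(\C)C(=O)OC)[C@H](C)[C@H](O)[C@H](C[C@H](C)[C@H](OC(=O)CC(C)C)[C@@H]1C[C@H](C)C[C@]2(C[C@@H](C)C[C@@H]([C@@H](O[Si](C)(C)C(C)(C)C)C(C)=O)O2)O1)OC(=O)CC(C)C | intermediate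
31 | C21 O-tert-butyldimethylsilyl ether of the target; (2E,5R,6S,7S,8S,10S,11S,12S,14S,16S,18S,20S,21R) | CCC(=O)O[C@H](C/C=C(\C)C(=O)OC)[C@H](C)[C@H](OC(C)=O)[C@H](C[C@H](C)[C@H](OC(=O)CC(C)C)[C@@H]1C[C@H](C)C[C@]2(C[C@@H](C)C[C@@H]([C@@H](O[Si](C)(C)C(C)(C)C)C(C)=O)O2)O1)OC(=O)CC(C)C | intermediate
32 | CNP0165569.4; (2E,5R,6S,7S,8S,10S,11S,12S,14S,16S,18S,20S,21R) | CCC(=O)O[C@H](C/C=C(\C)C(=O)OC)[C@H](C)[C@H](OC(C)=O)[C@H](C[C@H](C)[C@H](OC(=O)CC(C)C)[C@@H]1C[C@H](C)C[C@]2(C[C@@H](C)C[C@@H]([C@@H](O)C(C)=O)O2)O1)OC(=O)CC(C)C | target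

**Step count and risks**

Total step count: 23. Longest linear sequence: 16 steps (steps 1–8, then 16–23); the C1–C8 aldehyde takes steps 9–11 and 13–15, with step 12 as a one-step side branch.

Steps most likely to fail:

Step 3 (asymmetric pyrone hydrogenation on a new 6-substituent; ee, over-reduction, sense of induction). The fallback sets out from 3 and comes back at 5. Non-selective hydrogenation of 3 (H2, Rh/Al2O3, EtOAc) gives the racemic cis-lactone (±)-cis-6-[(benzyloxy)methyl]-4-methyltetrahydro-2H-pyran-2-one F1. Aminolysis with (S)-1-phenylethylamine (AlMe3, toluene) gives two diastereomeric hydroxy amides, from which (3S,5S)-6-(benzyloxy)-5-hydroxy-3-methyl-N-[(1S)-1-phenylethyl]hexanamide F2 is separated by crystallisation or chromatography. Acid-catalysed relactonisation (TsOH, toluene, 80 °C) then gives 5, so the stereocentres come from a classical resolution instead of asymmetric catalysis.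

Step 7 (statistical mono-addition to the dialdehyde, chelation selectivity, handling of recovered 10). The fallback sets out from 9 and comes back at 12, moving the symmetry-breaking to the robust diol. Mono-acylation of 9 (t-BuCOCl 1.0 equiv, pyridine, −20 °C, diol recycled) gives the mono-pivalate [(2S,4S,6S,8S,10S)-8-(hydroxymethyl)-4,10-dimethyl-1,7-dioxaspiro[5.5]undecan-2-yl]methyl 2,2-dimethylpropanoate F3. Dess–Martin oxidation gives the aldehyde pivalate F4. Addition of excess CH2=C(MgBr)CH2SiMe3 with MgBr2·OEt2 and a Et3SiOTf quench gives the TES-protected allylsilane pivalate F5. Removal of the pivalate with i-Bu2AlH (−78 °C) gives the primary alcohol F6, and Dess–Martin oxidation of F6 gives 12.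

Step 16 (Sakurai union: PMB or spiroketal sensitivity to SnCl4, level of chelation control at C8). The fallback sets out from 15 and 24 and comes back at 26. The union is run with the monodentate Lewis acid BF3·OEt2 (CH2Cl2, −78 °C), where polar Felkin–Anh control gives mainly the 7,8-anti product, the (8R)-epimer of 25 F7. Mitsunobu esterification of F7 with 3-methylbutanoic acid (PPh3, diisopropyl azodicarboxylate, toluene, 0 °C) inverts C8 and gives 26 directly, so C8 is set by SN2 inversion instead of chelation-controlled addition.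

**Further compounds**

F1 | step 3 | (±)-cis-6-[(benzyloxy)methyl]-4-methyltetrahydro-2H-pyran-2-one (racemate) | C(OCc1ccccc1)[C@@H]2C[C@H](C)CC(=O)O2.C(OCc1ccccc1)[C@H]2C[C@@H](C)CC(=O)O2
F2 | step 3 | (3S,5S)-6-(benzyloxy)-5-hydroxy-3-methyl-N-[(1S)-1-phenylethyl]hexanamide | C(OCc1ccccc1)[C@@H](O)C[C@H](C)CC(=O)N[C@@H](C)c2ccccc2
F3 | step 7 | [(2S,4S,6S,8S,10S)-8-(hydroxymethyl)-4,10-dimethyl-1,7-dioxaspiro[5.5]undecan-2-yl]methyl 2,2-dimethylpropanoate | OC[C@@H]1C[C@H](C)C[C@]2(C[C@@H](C)C[C@@H](COC(=O)C(C)(C)C)O2)O1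
F4 | step 7 | [(2S,4S,6S,8S,10S)-8-formyl-4,10-dimethyl-1,7-dioxaspiro[5.5]undecan-2-yl]methyl 2,2-dimethylpropanoate | O=C[C@@H]1C[C@H](C)C[C@]2(C[C@@H](C)C[C@@H](COC(=O)C(C)(C)C)O2)O1
F5 | step 7 | [(2S,4S,6S,8S,10S)-4,10-dimethyl-8-{(1S)-1-[(triethylsilyl)oxy]-2-[(trimethylsilyl)methyl]prop-2-en-1-yl}-1,7-dioxaspiro[5.5]undecan-2-yl]methyl 2,2-dimethylpropanoate | C=C(C[Si](C)(C)C)[C@H](O[Si](CC)(CC)CC)[C@@H]1C[C@H](C)C[C@]2(C[C@@H](C)C[C@@H](COC(=O)C(C)(C)C)O2)O1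
F6 | step 7 | [(2S,4S,6S,8S,10S)-4,10-dimethyl-8-{(1S)-1-[(triethylsilyl)oxy]-2-[(trimethylsilyl)methyl]prop-2-en-1-yl}-1,7-dioxaspiro[5.5]undecan-2-yl]methanol | C=C(C[Si](C)(C)C)[C@H](O[Si](CC)(CC)CC)[C@@H]1C[C@H](C)C[C@]2(C[C@@H](C)C[C@@H](CO)O2)O1
F7 | step 16 | (8R)-epimer of 25 (2E,5R,6S,7S,8R,11S,12S,14S,16S,18S,20S,21R) | CCC(=O)O[C@H](C/C=C(\C)C(=O)OC)[C@H](C)[C@H](OCc1ccc(OC)cc1)[C@@H](CC(=C)[C@H](O[Si](CC)(CC)CC)[C@@H]2C[C@H](C)C[C@]3(C[C@@H](C)C[C@@H]([C@@H](O[Si](C)(C)C(C)(C)C)C(C)=O)O3)O2)O
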